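The readings are calculated with constants of no real substance; the scatter is artificial.

How far the electrophile gets in violet and teal depends on how much nucleophile stays free during the run, so you read that from the earlier runs.

common to all: electrophile 20 mM

| flask | nucleophile | remark | time |
|---|---|---|---|
| summer | 1.2 equiv | run made earlier |  |
| midnight | 3.3 equiv | run made earlier |  |
| violet | 2.00 equiv |  | 2.0 d |
| teal | 4.00 equiv |  | 2.0 d |

- summer (time / h: electrophile / %, target / %): 2.00: 94.8, 5.3; 4.00: 89.7, 8.5; 6.00: 85.6, 13.3; 12.0: 77.1, 21.1; 25.0: 64.4, 28.8
- midnight (time / h: electrophile / %, target / %): 2.00: 85.8, 12.5; 6.00: 66.2, 27.7; 12.0: 47.2, 38.0; 15.0: 41.1, 38.8; 25.0: 26.7, 39.7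

(standard deviation of a reading: 0.5 percentage points)

- the analysis behind the earlier runs scatters by 0.5 percentage points, standard deviation

- part of the electrophile that has reacted at the end, violet
- part of the electrophile that has reacted at the end, teal
- what raising the equivalents of nucleophile from its lowest to its highest value here does to the part of the electrophile that has reacted (changes below 5 percentage points count as none) (it falls / no change / it rises)

Let c be the electrophile charge, e the equivalents of nucleophile charged and x the part of the electrophile reacted. Treat the log decay of the electrophile as pseudo-first-order, with slope k times the free nucleophile. The first midnight reading gives k = 1.16 L mol⁻¹ h⁻¹, and the first summer reading gives 1.11 L mol⁻¹ h⁻¹.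

Between 15.0 h and 25.0 h the midnight slope implies 1.86 equivalents of free nucleophile, against 3.3 equiv charged. Dividing the loss by the mean x gives ν = 2.18, the nucleophile cost: equivalents of nucleophile gone per electrophile reacted. The summer run, read the same way from 12.0 h to 25.0 h, gives 2.06.

Now iterate for violet, with L = kcT = 1.11 per equivalent:

no nucleophile lost: x = 89.2%

mean of e and e − νx put back: x = 68.2%

once more: x = 75.3%

The weak link is that straight mean, since the free nucleophile falls along a curve. Integrating with constant ν replaces it, where g = exp((e − ν)L):

x = e(g − 1)/(ge − ν)

violet: x = 66.9%

teal: x = 93.5%

The forecast gave 68% for violet and 91% for teal, with the trend it rises, but it read the slowdown as “slow loss of active reagent”, whereas this reckoning reads it as a cost per electrophile reacted.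

The simulation gives 65.9% for violet and 92.2% for teal. As for the part reacted when the equivalents of nucleophile go from violet's to teal's, it rises, by 26 percentage points, and that difference in equivalents is the main reason.

    electrophile + nucleophile → acid set free + target (k = 1.20 L mol⁻¹ h⁻¹)
    nucleophile + acid set free ⇌ protonated nucleophile, settled at all times (K = 2.30 × 10⁵ L mol⁻¹)
    nucleophile + target → over-reaction product (k = 1.00 L mol⁻¹ h⁻¹)
    electrophile + acid set free ⇌ idle adduct, settled at all times (K = 60.0 L mol⁻¹)

In violet, the charged nucleophile no longer free, per electrophile reacted, comes to 2.39 at the end, against the reading ν = 2.18 from the earlier runs. Each reacted electrophile takes one nucleophile, its acid set free takes a second as protonated nucleophile, and over-reaction adds the remainder. Without that joining, violet reaches 81.1% rather than 65.9%, so the joining, together with the time given, is part of why violet stops where it does.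

For the neighbour of teal charged with 2.40 equiv, ν gives x = 75.2%; the simulation gives 73.8%.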